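The numbers are made up; what happens was integrated by code.

I started with the easy step: the turnover takes a fresh carrier and hands it back as spent carrier, while the pairing step removes two fresh carrier for good.

substrate 0.80 M; salt in the second phase 2.40 M; spent carrier 20 mM; volume of the second phase over the first 2.0

    substrate + fresh carrier → target + spent carrier (k1 = 0.17 L mol⁻¹ s⁻¹)
    spent carrier + salt in the second phase ⇌ fresh carrier + spent salt in the second phase (K2 = 0.97, k2 = 6.3 L mol⁻¹ s⁻¹)
    spent carrier → spent catalyst A (k3 = 0.0021 s⁻¹)
    2 fresh carrier → spent catalyst B (k4 = 0.17 L mol⁻¹ s⁻¹)

- for a step with 2 of a species take k times the square, and two of it per event
- in the second phase: salt in the second phase, spent salt in the second phase; everything else is in the first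
- charges count per volume of the first phase; a concentration in a rate is the amount of a species over the volume of its own phase; every rate counts per litre of the first phase
- a form made of two catalysts counts as two
- charge of substrate (flask): 0.80 M

* the form that holds most of the catalyst when 50 % of the substrate are converted (spent carrier / spent catalyst B / fresh carrier / spent catalyst A)
* its share of the catalyst then
* apparent order in salt in the second phase when 50 % of the substrate are converted (percent change of the rate of making target for one percent more salt in the second phase charged)
* apparent order in spent carrier when 50 % of the substrate are converted (percent change of the rate of making target for one percent more spent carrier charged)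
* factor on the rate of making target when 50 % of the substrate are converted if spent carrier is charged twice over

With the charges as they stand, spent carrier returns through the exchange at 450 min⁻¹ per spent carrier, much faster than fresh carrier turns over at 8.2 min⁻¹, so I first counted the working catalyst in this flask as fresh carrier. Then I divided the two loss rates and went to logarithms. On that count the logarithm of c(fresh carrier) falls in step with the logarithm of c(substrate), and the slope is N = 2.00, twice the pairing constant over the turnover constant: the proportional loss of fresh carrier per proportional loss of substrate, a selectivity factor between dying and working. N holds no charge of catalyst. At half conversion this reckoning gives 25.0 % of the catalyst working.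

Was one number enough? For half conversion I reckoned the salt in the second phase at 0.990 M and the spent salt at 0.210 M, each in its own phase, which gave about 0.230 spent carrier per fresh carrier. Spent carrier escapes pairing, so at half conversion the slope could ease to 1.63, and that slope taken over the whole way gives 32.4 % in fresh and spent carrier together. I therefore committed to 67.6 % to 75.0 % in the two spent catalysts together. Most of that should be spent catalyst B, since at half conversion, reckoning a quarter of the charge as fresh, pairing takes 0.102 min⁻¹ per fresh carrier, more than the 0.0289 min⁻¹ leaking to spent catalyst A.

The forecast gave spent catalyst B at 69 % (65 % to 72 %) for that form by itself and, reasoning that “At fixed conversion, rate ∝ fresh carrier”, orders of 0.23 in salt in the second phase and 1.14 in spent carrier, with a factor of 2.14 on the rate of making target for twice the spent carrier.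

This flask reached half conversion at 8.29 min, with spent catalyst B holding 68.8 % of the catalyst and orders of 0.23 in salt in the second phase and 1.1 in spent carrier. Fresh and spent carrier together held 25.5 %, beside the 25.0 % given by N, leaving 74.5 % in the two spent catalysts. N = 2.00 holds no charge, which puts the rate of making target at half conversion up by a factor of 2 when twice the spent carrier is charged; that flask gave a factor of 2.14.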